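A direct plan would etherify 3,4-diacetoxy-2,6-dibromobenzyl bromide A1 with 3-cyclohexene-1-methanol A2, would oxidise the alkene to the 1,2-dione A3, would make ring B by Br2-driven dehydrogenation and threefold bromination to the diacetate A4, and would end with deacetylation. Its weakest steps would be:
- the bromination–aromatisation of A3, an unprecedented cascade that would expose the benzylic ether to Br2 and HBr;
- the glycol-to-dione oxidation, which would give an unstable 1,2-dione only to rebuild an available aromatic ring;
- the AgOTf-assisted coupling of A1 with A2, which would ionise a benzylic bromide beside labile aryl acetates.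

The route rests on disconnecting the ring B benzylic C–O bond back to a methyl C–H. Ring B enters as 3,4,6-tribromo-5-methyl-o-benzoquinone, two steps from 4-methylcatechol. Because ring B has its C4 oxygen para to the benzylic carbon and bromine on C2, C5 and C6, this quinone offers nucleophiles no ring C–H and can only tautomerise to a para-quinone methide, which the ring A benzylic alcohol captures, as in the presumed biogenesis of algal bromophenol ethers. One redox-neutral operation thus forms the ether bond and delivers ring B as the free, fully brominated catechol. No carbocycle is built or aromatised, no 1,2-diketone is handled, and no benzylic halide or AgOTf is needed.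

Key step: step 7

Assumption: the target is achiral, so no configuration has to be set; in step 5 the order of the second and third brominations is assumed and does not change the product.

Step 1
Reactants: 1 isovanillin (3-hydroxy-4-methoxybenzaldehyde)
Product: 3 2,6-dibromo-3-hydroxy-4-methoxybenzaldehyde, via 2-bromoisovanillin 2 (not isolated)
Conditions: Br2 (2.2 equiv), NaOAc (2.5 equiv), AcOH, rt → 45 °C
Reagents that add atoms: bromine, BrBr
Why: Electrophilic aromatic bromination in which the free C3–OH, the strongest donor of the ring, directs first to its ortho carbon C2 and then to its para carbon C6, while C5, activated only by the methoxy group, should stay unsubstituted and so fixes the ring A pattern with its C5–H.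

Step 2
Reactants: 3 2,6-dibromo-3-hydroxy-4-methoxybenzaldehyde
Product: 4 2,6-dibromo-3,4-dihydroxybenzaldehyde
Conditions: BBr3 (3 equiv), CH2Cl2, −78 °C → rt; ice–water
Reagents that add atoms: none
Why: Lewis-acid cleavage of the aryl methyl ether (O–B coordination, then SN2 attack of bromide on the methyl group), placed here because no benzylic ether yet exists that BBr3 would destroy.

Step 3
Reactants: 4 2,6-dibromo-3,4-dihydroxybenzaldehyde
Product: 5 3,4-bis(tert-butyldimethylsilyloxy)-2,6-dibromobenzaldehyde
Conditions: TBSCl (2.6 equiv), imidazole (5 equiv), DMF, 0 °C → rt
Reagents that add atoms: tert-butyldimethylsilyl chloride, CC(C)(C)[Si](C)(C)Cl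
Why: Imidazole-mediated O-silylation of both phenols (substitution at silicon through the N-silylimidazolium ion) gives ethers that carry no acidic O–H, are weak donors and should be inert to the later proton-shuttle catalyst, yet fall to buffered fluoride.

Step 4
Reactants: 5 3,4-bis(tert-butyldimethylsilyloxy)-2,6-dibromobenzaldehyde
Product: 6 [3,4-bis(tert-butyldimethylsilyloxy)-2,6-dibromophenyl]methanol
Conditions: i-Bu2AlH (1.2 equiv), CH2Cl2, −78 °C; aq potassium sodium tartrate
Reagents that add atoms: none
Why: Carbonyl reduction by hydride addition of i-Bu2AlH to the aldehyde at −78 °C, where neither aryl silyl ether cleavage nor bromine–metal exchange should compete, and without the alkoxide medium that a NaBH4 reduction in an alcohol would bring.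

Step 5
Reactants: 7 4-methylcatechol
Product: 10 3,4,6-tribromo-5-methylbenzene-1,2-diol, via 4-bromo-5-methylcatechol 8 (not isolated), via 3,4-dibromo-5-methylcatechol 9 (not isolated)
Conditions: Br2 (3.05 equiv), AcOH, 10 °C → rt; aq NaHSO3 wash
Reagents that add atoms: bromine, BrBr
Why: Exhaustive electrophilic aromatic bromination in which each of the three ring C–H positions is ortho or para to a hydroxyl, while the unbuffered HBr keeps the catechol in the reduced state and the exact bromine charge leaves the methyl group untouched.

Step 6
Reactants: 10 3,4,6-tribromo-5-methylbenzene-1,2-diol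
Product: 11 3,4,6-tribromo-5-methylcyclohexa-3,5-diene-1,2-dione (the o-quinone of 10)
Conditions: NaIO4 (1.1 equiv), H2O–CH2Cl2, 0 °C, 10 min, dark; organic layer dried (Na2SO4) and used the same day
Reagents that add atoms: none
Why: Periodate oxidation of a catechol through a cyclic aryl periodate ester that collapses to the o-quinone and iodate; the fully substituted halo-o-quinone should pass at once into the organic layer, where the base-free, slightly acidic medium gives the methyl group no occasion to enolise.

Step 7
Reactants: 11 3,4,6-tribromo-5-methylcyclohexa-3,5-diene-1,2-dione; 6 [3,4-bis(tert-butyldimethylsilyloxy)-2,6-dibromophenyl]methanol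
Product: 13 3,4-bis(tert-butyldimethylsilyloxy)-2,6-dibromobenzyl 2,5,6-tribromo-3,4-dihydroxybenzyl ether, via quinone methide 12 (not isolated)
Conditions: 6 (1.0 equiv), 2,6-lutidine (0.3 equiv), AcOH (0.3 equiv), 4 Å MS, CH2Cl2, 0 °C → rt, dark, Ar; 11 (1.3 equiv) added over 3 h; aq Na2S2O4 wash
Reagents that add atoms: none
Why: Proposed new method: 2,6-lutidine removes a proton from the C5 methyl group of 11, which is vinylogous to the C1 carbonyl and is the only enolisable position, and O-protonation by the acetic acid partner gives the 2-hydroxy-para-quinone methide 12; the primary hydroxyl of 6 then adds to the exocyclic CH2 of 12 in a 1,6-fashion and the ring regains its aromatic sextet as the free catechol, so that the step is a redox-neutral isomerisation–addition that moves the oxidation level of the quinone to the benzylic carbon. The closest known reaction types are the base-catalysed isomerisation of 4-alkyl-o-benzoquinones to para-quinone methides, which water and alcohols then attack at the side chain, and the dehydrogenative alkoxylation of 2,6-disubstituted 4-methylphenols through quinone methides; what is new is the use of a methyl-substituted trihalo-o-quinone and of a near-stoichiometric, hindered benzylic alcohol. No ring is closed and no stereocentre is formed. The step needs attack at the exocyclic carbon and not at the ring, reaction of the benzylic hydroxyl and not of a phenol, and no oxidation of 6 by 11: the bromines on all three ring carbons leave 11 without a ring C–H for conjugate addition, and the two silyl ethers deprive 6 of every phenolic O–H, block its own para-quinone methide and leave its ring too electron-poor for C5 alkylation or electron transfer. Phenolic adducts of 12 with the product catechol would revert, because an aryloxide is a far better leaving group than the alkoxide of 6, so the dialkyl ether is the thermodynamic sink. Slow addition keeps free 11 low so that the product catechol is not re-oxidised by redox exchange, and the dithionite wash returns unused 11 to 10 for recycling.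

Step 8
Reactants: 13 3,4-bis(tert-butyldimethylsilyloxy)-2,6-dibromobenzyl 2,5,6-tribromo-3,4-dihydroxybenzyl ether
Product: 14 2,6-dibromo-3,4-dihydroxybenzyl 2,5,6-tribromo-3,4-dihydroxybenzyl ether (target)
Conditions: Bu4NF (2.4 equiv), AcOH (3 equiv), degassed THF, 0 °C, Ar; cold pH 5 phosphate buffer
Reagents that add atoms: none
Why: Fluoride-induced desilylation of the two aryl silyl ethers through pentacoordinate silicon, buffered with acetic acid so that each phenol is protonated as it is released and neither an air-sensitive catecholate nor a para-phenoxide able to expel the benzylic alkoxide should persist.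

Compound list
1 | isovanillin (3-hydroxy-4-methoxybenzaldehyde) | COc1ccc(C=O)cc1O | starting material
2 | 2-bromoisovanillin (2-bromo-3-hydroxy-4-methoxybenzaldehyde), not isolated | COc1ccc(C=O)c(Br)c1O | intermediate
3 | 2,6-dibromo-3-hydroxy-4-methoxybenzaldehyde | COc1cc(Br)c(C=O)c(Br)c1O | intermediate
4 | 2,6-dibromo-3,4-dihydroxybenzaldehyde | Oc1cc(Br)c(C=O)c(Br)c1O | intermediate
5 | 3,4-bis(tert-butyldimethylsilyloxy)-2,6-dibromobenzaldehyde | CC(C)(C)[Si](C)(C)Oc1cc(Br)c(C=O)c(Br)c1O[Si](C)(C)C(C)(C)C | intermediate
6 | [3,4-bis(tert-butyldimethylsilyloxy)-2,6-dibromophenyl]methanol | CC(C)(C)[Si](C)(C)Oc1cc(Br)c(CO)c(Br)c1O[Si](C)(C)C(C)(C)C | intermediate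
7 | 4-methylcatechol (4-methylbenzene-1,2-diol) | Cc1ccc(O)c(O)c1 | starting material
8 | 4-bromo-5-methylcatechol (4-bromo-5-methylbenzene-1,2-diol), not isolated | Cc1cc(O)c(O)cc1Br | intermediate
9 | 3,4-dibromo-5-methylcatechol (3,4-dibromo-5-methylbenzene-1,2-diol), not isolated | Cc1cc(O)c(O)c(Br)c1Br | intermediate
10 | 3,4,6-tribromo-5-methylbenzene-1,2-diol | Cc1c(Br)c(O)c(O)c(Br)c1Br | intermediate
11 | 3,4,6-tribromo-5-methylcyclohexa-3,5-diene-1,2-dione (key-step precursor) | CC1=C(Br)C(=O)C(=O)C(Br)=C1Br | intermediate
12 | 2,3,5-tribromo-6-hydroxy-4-methylidenecyclohexa-2,5-dien-1-one (quinone methide), not isolated | C=C1C(Br)=C(O)C(=O)C(Br)=C1Br | intermediate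
13 | 3,4-bis(tert-butyldimethylsilyloxy)-2,6-dibromobenzyl 2,5,6-tribromo-3,4-dihydroxybenzyl ether | CC(C)(C)[Si](C)(C)Oc1cc(Br)c(COCc2c(Br)c(O)c(O)c(Br)c2Br)c(Br)c1O[Si](C)(C)C(C)(C)C | intermediate
14 | 2,6-dibromo-3,4-dihydroxybenzyl 2,5,6-tribromo-3,4-dihydroxybenzyl ether (CNP0152798.0, achiral) | Oc1cc(Br)c(COCc2c(Br)c(O)c(O)c(Br)c2Br)c(Br)c1O | target

Total step count: 8. Longest linear sequence: 6 steps (steps 1, 2, 3, 4, 7 and 8); steps 5 and 6 form the two-step ring B branch.

Steps most likely to fail

Step 7 (carries the label). Tautomerisation of 11 may be slower than redox exchange between free quinone and the product catechol, which would over-oxidise the benzylic carbon. The quinone methide may also be captured by adventitious water or may oligomerise before the hindered alcohol reaches it, and bromide may be displaced from the quinone by addition–elimination. The fallback uses known chemistry, sets out from 10 and returns at 13. Side-chain bromination of 10 with one further equivalent of Br2 in warm AcOH, the classical conversion of ring-saturated para-cresols into para-hydroxybenzyl bromides, would give 2,3,6-tribromo-4,5-dihydroxybenzyl bromide F1. Free para-hydroxybenzyl bromides of this kind are displaced by alcohols without a promoter, so stirring F1 with 6 and solid NaHCO3 in MeCN–CH2Cl2 at room temperature under argon should give 13.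

Step 6. The quinone may enolise and add water during the two-phase oxidation, or may decay when its solution is dried and stored. The fallback sets out from 10 and returns at 13 without isolating any quinone. It is a one-flask dehydrogenative alkoxylation, as known for the oxidation of 4-methylphenols to 4-(alkoxymethyl)phenols. 10 and 6 would be treated with 2,3-dichloro-5,6-dicyano-1,4-benzoquinone (1.0 equiv) over 4 Å MS in CH2Cl2 at 0 °C, so that 11 or 12 is consumed by 6 as it forms, and the insoluble hydroquinone would be filtered off. No new compound would be isolated on this way, hence the entry F0 below.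

Step 8. Fluoride may trigger loss of the benzylic ether by 1,6-elimination from a ring A para-phenoxide, or the catechols may oxidise in air during desilylation. The fallback sets out from 4 and returns at 14 with a protecting group that is removed without fluoride or base. Reduction of 4 with NaBH4 in EtOH at 0 °C would give 2,6-dibromo-3,4-dihydroxybenzyl alcohol F2. Condensation of F2 with PhB(OH)2 (toluene, 4 Å MS) would tie the ring A catechol as the cyclic boronate (4,6-dibromo-2-phenyl-1,3,2-benzodioxaborol-5-yl)methanol F3. Coupling of F3 with 11 under the conditions of step 7 would give 2,5,6-tribromo-3,4-dihydroxybenzyl (4,6-dibromo-2-phenyl-1,3,2-benzodioxaborol-5-yl)methyl ether F4; migration of the boronate between the two catechols would not matter, since every such isomer leads to the same product. Transesterification of F4 with pinacol (1.2 equiv) in degassed THF at room temperature under argon would release 14, and a hexane wash would remove the pinacol boronate.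

Further compounds
F1 | step 7 | 2,3,6-tribromo-4,5-dihydroxybenzyl bromide | BrCc1c(Br)c(O)c(O)c(Br)c1Br
F0 | step 6 | none | none
F2 | step 8 | 2,6-dibromo-3,4-dihydroxybenzyl alcohol | OCc1c(Br)cc(O)c(O)c1Br
F3 | step 8 | (4,6-dibromo-2-phenyl-1,3,2-benzodioxaborol-5-yl)methanol | OCc1c(Br)cc2OB(c3ccccc3)Oc2c1Br
F4 | step 8 | 2,5,6-tribromo-3,4-dihydroxybenzyl (4,6-dibromo-2-phenyl-1,3,2-benzodioxaborol-5-yl)methyl ether | Oc1c(O)c(Br)c(COCc2c(Br)cc3OB(c4ccccc4)Oc3c2Br)c(Br)c1Br
A1 | direct plan | 3,4-diacetoxy-2,6-dibromobenzyl bromide | CC(=O)Oc1cc(Br)c(CBr)c(Br)c1OC(C)=O
A2 | direct plan | 3-cyclohexene-1-methanol (racemic) | OCC1CCC=CC1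
A3 | direct plan | 3,4-diacetoxy-2,6-dibromobenzyl (3,4-dioxocyclohexyl)methyl ether (racemic) | CC(=O)Oc1cc(Br)c(COCC2CCC(=O)C(=O)C2)c(Br)c1OC(C)=O
A4 | direct plan | 3,4-diacetoxy-2,6-dibromobenzyl 2,5,6-tribromo-3,4-dihydroxybenzyl ether | CC(=O)Oc1cc(Br)c(COCc2c(Br)c(O)c(O)c(Br)c2Br)c(Br)c1OC(C)=O
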